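## The problem

Gnetumontanin B (26) is made of two trans-2,3-diaryl-2,3-dihydrobenzofurans. Benzofuran locants are used throughout, unprimed for the inner ring system (O1, C2, C3 and ring A, C3a–C7a) and primed for the outer one (O1', C2', C3' and ring B, C3a'–C7a'). The two halves are joined by the C2–C7' bond; ring A carries the (E)-4-hydroxystyryl group at C6, C3 and C3' each carry a 3,5-dihydroxyphenyl group, and C2' a 2,4-dihydroxyphenyl group.

The four stereocentres form two vicinal pairs, (2S,3S) and (2'S,3'S), both trans. The flat ring B holds the pairs apart, so neither can be expected to steer the other and each must be set by a reagent. Inside a pair, the oxygen-bearing carbon can govern its neighbour as long as the diarylmethine hydrogen is still acidic, that is, at the ketone stage.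

C2 and C2' are benzylic ether carbons attached to aryl rings with ortho and para oxygen, so both C–O bonds ionise easily under acid. The doubly benzylic C3–H and C3'–H lie beta to a phenoxide leaving group and invite base-induced ring opening. The nine phenols are oxidation-prone, and the E-stilbene rules out hydrogenolysis and long exposure to acid or light.

Ring B is a 1,2,3,4-tetrasubstituted benzene in which C5' and C7' are both activated by the two oxygens, so the carbon substituent at C7' cannot be placed by electrophilic substitution once the ring is closed. The feature that opens the problem is that O1' (on C7a') and C2 (on C7') sit on neighbouring carbons of ring B, directly beside C3a', which holds the C3' side chain. They are the two ends of a C7'–C7a' aryne, across which a tethered alkoxide and an external one-carbon electrophile can be added in one operation.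

## Retrosynthesis

**Nine O–CH3 bonds (26 from 25).** The last operation frees the phenols of nonamethyl ether 25. Methyl is preferred to benzyl (hydrogenolysis would attack the stilbene and the benzylic C–O bonds), to silyl (lost or migrating under alkoxide and lithium amide) and to acetal groups (which would draw lithiation away from fluorine). It also lets every aromatic ring be bought with its oxygens in place. The forward step must cleave nine ethers without ionising C2–O1 or C2'–O1'.

**O1–C7a (25 from 22).** The inner ring is opened at the aryl–oxygen bond, giving fluoro alcohol 22. Cutting the alkyl–oxygen bond O1–C2 instead would mean substitution at a carbon that ionises at once. Making the aryl–oxygen bond leaves C2 and C3 untouched, so the trans ring follows from the relative configuration of 22 with retention at both centres. The forward reaction is addition of the alkoxide to the ring A aryne 23, and aryllithium 24 needs only a proton.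

**Carbinol C–H, then C3–C3a (22 from 21, 21 from 15 and 20).** Alcohol 22 is the reduction product of ketone 21. The C3–H of 21 is doubly benzylic and alpha to the carbonyl, so its epimers interconvert and one catalyst-controlled hydride transfer can set C2 and, through it, C3. Ketone 21 is cut at C3–C3a into benzyl ketone 15 and aryl bromide 20 (enolate arylation). The neighbouring cut, C2–C3 between an aldehyde and a diarylmethyl anion, would need a separate three-step diarylmethane and a selective benzylic deprotonation beside a fluoroarene. The forward coupling must join a doubly ortho-substituted bromide without touching C–F or the stilbene.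

**C–Br and the alkene (20 from 18, 18 from 16 and 17).** Bromide 20 comes from fluorostilbene 18 by metalation between fluorine and methoxy (aryllithium 19) and bromination. Stilbene 18 comes from aldehyde 16 and phosphonate 17 by olefination. Ring A is therefore bought, not built, and its E-alkene is set in the first step of the branch.

**C2–C3 (15 from 14, 14 from 11 and 12).** Ketone 15 is the oxidation product of alcohol 14, which is cut into aldehyde 11 and the benzyl Grignard reagent 13 made from chloride 12. The aldehyde carbon of 11 becomes C2; nothing is asked of the addition but chemoselectivity, since the new carbinol centre is oxidised away.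

**O1'–C7a' and C7'–C2 (11 from 7 and 8).** Both bonds sit on adjacent carbons of ring B and are cut together, which leads to aryne 9 flanked by a tethered alkoxide and, after addition, to aryllithium 10 and DMF (8). The alternatives are worse. Closing O1'–C7a' first and formylating afterwards cannot tell C7' from C5' or from the more electron-rich resorcinol rings. Carrying the C7' carbon from the start needs a 1,2,3,4-tetrasubstituted halide that must survive enolate arylation and reduction. Precursor 7 has no ring, and its ring B is the substitution pattern of a catalogue bromide. The forward step must metalate next to fluorine only, close the five-membered ring, and keep the carbanion alive until DMF arrives.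

**Carbinol C–H, then C3'–C3a' (7 from 6, 6 from 4 and 5).** As in the inner half, alcohol 7 comes from an epimerisable triaryl ketone, 6, by dynamic kinetic reduction. Ketone 6 is cut into deoxybenzoin 4 and 2-bromo-3-fluoroanisole 5, which supplies fluorine, methoxy and the attachment carbon in the right order.

**Acyl–aryl bond (4 from 1 and 2).** Deoxybenzoin 4 is cut at the carbonyl–aryl bond into acid 1 (activated as mixed anhydride 3) and 1,3-dimethoxybenzene 2, whose C4 is the natural site of acylation.

## Roads not taken

**Alternative 1:** This road cuts C2–C3 and C2'–C3' at once. In the forward step Rh2(DOSP)4, as the single enantiomer that leads to the (2S,2'S) series, would decompose two aryl diazoacetate units, and each carbene would insert into the benzylic C–H of the neighbouring aryl benzyl ether. Both dihydrofuran rings close in one flask to the pentamethyl ether dimethyl ester with CO2Me at C3 and C3', A1.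
- Merits: one catalytic step makes both rings and all four stereocentres, and the precursor is assembled by simple etherifications. On ring-forming step count this is better than the chosen plan.
- Weak points:
  - A1 has esters where the target has 3,5-dihydroxyphenyl groups. Exchanging each ester for an aryl ring needs either de novo construction of a resorcinol or a decarboxylative arylation through a C3 radical or organometal, twice, at crowded centres.
  - Insertions of this type tend to favour the cis ring kinetically, so an epimerisation at C3 would have to be added while the ester is still there.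
  - The second insertion is a case of double stereodifferentiation.
  - The stilbene is a competent cyclopropanation partner for either carbene.
- Comparison: the chosen plan has the C3 and C3' aryl groups in place from the first C–C bond, the trans geometry follows from a retentive C–O closure, and no carbene ever meets the alkene.

**Alternative 2:** This road cuts ring A itself, at the bonds that join two alkyne-derived carbons (C3a and one oxygen-bearing neighbour) to a four-carbon vinylketene unit. On heating, a styryl-substituted cyclobutenone and a silyloxyalkyne would pass through 4π opening, [2+2] addition, a second 4π opening and 6π closure (Danheiser benzannulation). The product is the ring A resorcinol mono-triisopropylsilyl ether carrying C3, the silylated C2 carbinol and the complete outer ring system, A2.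
- Merits: ring A arises with unambiguous regiochemistry and with its two oxygens differentiated, the C2/C3 pair can be set earlier by acyclic aldol chemistry, and no strong base is used once the stilbene is present. In these respects it is at least as good as the chosen plan.
- Weak points:
  - Ring A is only a 5-substituted resorcinol, yet here it costs a cyclobutenone synthesis plus an ynol ether homologation on a substrate that already carries four stereocentres.
  - The thermal cascade must be survived by a propargylic, benzylic C3–H and by a C2 silyl ether flanked by the donor oxygens of ring B.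
  - The alkyne is heavily encumbered.
  - After A2 the O1–C2 bond still has to be made by substitution at the most ionisable carbon of the molecule.
  - The outer ring must come from another method anyway.
- Comparison: the chosen plan uses the local symmetry of ring A (bought as aldehyde 16), closes the inner ring at the aryl–oxygen bond with retention, and needs no step above 90 °C.

**Alternative 3:** This road cuts C2'–C3' and O1'–C2' in a [4+1] sense. Cs2CO3 would release an ortho-quinone methide of ring B from a sulfone and a 2,4-dimethoxybenzylide from a chiral thiolanium salt. Conjugate addition forms C2'–C3', and displacement of the sulfide by the phenoxide forms O1'–C2'. The product is (2S,3S)-7-[(tert-butyldimethylsilyloxy)methyl]-2-(2,4-dimethoxyphenyl)-3-(3,5-dimethoxyphenyl)-4-methoxy-2,3-dihydrobenzofuran, A3.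
- Merits: the step is convergent, runs with a carbonate base, gives the trans ring by its mechanism and needs no organolithium. For the outer ring it is as good as or better than the chosen plan in mildness and convergence, and A3 reaches aldehyde 11 after desilylation and oxidation.
- Weak points:
  - The stereo-inducing element is a stoichiometric chiral sulfide that must control two new centres at once.
  - The sulfonium salt of a 2,4-dimethoxybenzyl group is itself a labile, ionisable electrophile.
  - The quinone methide precursor is a 1,2,3,4-tetrasubstituted phenol that has to be built with the C7' carbon already attached, which is the very substitution problem the aryne removes.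
- Comparison: the chosen plan offers catalytic stereocontrol of predictable sense, a catalogue bromide (5) that carries the whole ring B pattern, direct delivery of C2 at the aldehyde oxidation level, and a three-step cycle (arylation, reduction, aryne closure) that is simply repeated for the inner ring.

Key step: step 4

Assumption: compounds 1, 2, 5, 8, 12, 16 and 17 are taken as catalogue materials, and the hydrogen alpha to the carbonyl in 6 and 21 is taken to exchange in the amine–formate medium faster than the ketone is reduced.

## Route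

Step 1
Reactants: 1 3,5-dimethoxyphenylacetic acid; 2 1,3-dimethoxybenzene
Product: 4 1-(2,4-dimethoxyphenyl)-2-(3,5-dimethoxyphenyl)ethan-1-one, via mixed trifluoroacetic anhydride 3 (not isolated)
Conditions: (CF3CO)2O (2.5 equiv), 85% H3PO4 (cat.), 2 (3 equiv), CH2Cl2, 0 °C → rt
Reagents that add atoms: none
Why: Friedel–Crafts acylation of an activated arene by an acyl trifluoroacetate; 1,3-dimethoxybenzene reacts at C4, para to one methoxy and ortho to the other, and its excess should outcompete acylation of the dimethoxyphenyl ring of 1.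

Step 2
Reactants: 4 1-(2,4-dimethoxyphenyl)-2-(3,5-dimethoxyphenyl)ethan-1-one; 5 2-bromo-1-fluoro-3-methoxybenzene (2-bromo-3-fluoroanisole)
Product: 6 racemic 1-(2,4-dimethoxyphenyl)-2-(3,5-dimethoxyphenyl)-2-(2-fluoro-6-methoxyphenyl)ethan-1-one
Conditions: Pd(OAc)2 (5 mol %), XPhos (10 mol %), NaOtBu (2.2 equiv), toluene, 90 °C
Reagents that add atoms: none
Why: Palladium-catalysed α-arylation of a ketone enolate (Buchwald–Hartwig type); the benzylic enolate of 4 couples at C–Br, the bulky biaryl phosphine tolerates the two small ortho groups (F, OMe), C–F is inert, and the tertiary α-carbon of 6 cannot be arylated again.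

Step 3
Reactants: 6 racemic 1-(2,4-dimethoxyphenyl)-2-(3,5-dimethoxyphenyl)-2-(2-fluoro-6-methoxyphenyl)ethan-1-one
Product: 7 (1S,2S)-1-(2,4-dimethoxyphenyl)-2-(3,5-dimethoxyphenyl)-2-(2-fluoro-6-methoxyphenyl)ethan-1-ol
Conditions: RuCl[(S,S)-TsDPEN](p-cymene) (2 mol %), HCO2H/Et3N (3:2), DMF, 40 °C
Reagents that add atoms: none
Why: Noyori–Ikariya asymmetric transfer hydrogenation with dynamic kinetic resolution; the α-hydrogen of 6 (doubly benzylic, next to C=O) exchanges through the enol, so the ketone enantiomers interconvert. The (S,S) catalyst sets the (S) carbinol in the usual aryl alkyl ketone sense and should reduce faster the enantiomer in which hydride enters anti to the bulky 2-fluoro-6-methoxyphenyl group (Felkin–Anh), which fixes C2 as (S).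

Step 4
Reactants: 7 (1S,2S)-1-(2,4-dimethoxyphenyl)-2-(3,5-dimethoxyphenyl)-2-(2-fluoro-6-methoxyphenyl)ethan-1-ol; 8 N,N-dimethylformamide
Product: 11 (2S,3S)-2-(2,4-dimethoxyphenyl)-3-(3,5-dimethoxyphenyl)-4-methoxy-2,3-dihydro-1-benzofuran-7-carbaldehyde (trans), via aryne alkoxide 9 (not isolated), via C7'-lithio dihydrobenzofuran 10 (not isolated)
Conditions: LiTMP (lithium 2,2,6,6-tetramethylpiperidide, 2.2 equiv), THF, −78 → −30 °C; then 8 (5 equiv), −78 °C → rt; H2O
Reagents that add atoms: none
Why: The first equivalent of LiTMP gives the lithium alkoxide of 7, the second removes the ring B hydrogen next to fluorine (the future C7'–H), and on warming LiF is lost to give aryne 9 with the triple bond between C7' and C7a'. The tethered alkoxide can reach only C7a', the aryne carbon beside the side chain, and adds in the ring plane in a 5-exo-dig closure that forms O1'–C7a' and leaves the carbanion on C7' as aryllithium 10; attack at C7' would need a bridged ring and is excluded. DMF then acylates 10 and hydrolysis of the hemiaminal releases aldehyde 11, so the C7'–C2 bond is made in the same flask. The closest known reaction type is the benzyne cyclisation: aryne generation by ortho-lithiation and loss of LiF, intramolecular addition of a tethered nucleophile, and electrophile capture of the resulting aryllithium. No stereocentre is formed; only O–H, aryl C–H and C–F bonds are touched, so C2' and C3' are carried over with retention and the (1S,2S) alcohol maps onto the trans (2S,3S) ring. The step needs site-selective metalation, which is secured by fluorine as the strongest kinetic activator towards a hindered amide base that is not guided by methoxy coordination, and by the irreversible loss of LiF. It also needs the C3'–H to stay untouched, which its crowding, the adjacent alkoxide charge and the low temperature favour. Finally 10 must outlive the liberated amine until DMF arrives, which is helped by keeping the base near 2.2 equivalents, by the slow proton transfer from the hindered N–H and by re-cooling before the quench.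

Step 5
Reactants: 11 (2S,3S)-2-(2,4-dimethoxyphenyl)-3-(3,5-dimethoxyphenyl)-4-methoxy-2,3-dihydro-1-benzofuran-7-carbaldehyde; 12 1-(chloromethyl)-3,5-dimethoxybenzene
Product: 14 1-[(2S,3S)-2-(2,4-dimethoxyphenyl)-3-(3,5-dimethoxyphenyl)-4-methoxy-2,3-dihydro-1-benzofuran-7-yl]-2-(3,5-dimethoxyphenyl)ethan-1-ol (both carbinol epimers), via 3,5-dimethoxybenzylmagnesium chloride 13 (not isolated)
Conditions: 12, Mg, THF, 0 °C; then 11, −78 → 0 °C; H2O
Reagents that add atoms: none
Why: Grignard addition to a non-enolisable aryl aldehyde forms the C2–C3 bond; the new carbinol centre need not be controlled because it is oxidised in the next step.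

Step 6
Reactants: 14 1-[(2S,3S)-2-(2,4-dimethoxyphenyl)-3-(3,5-dimethoxyphenyl)-4-methoxy-2,3-dihydro-1-benzofuran-7-yl]-2-(3,5-dimethoxyphenyl)ethan-1-ol
Product: 15 1-[(2S,3S)-2-(2,4-dimethoxyphenyl)-3-(3,5-dimethoxyphenyl)-4-methoxy-2,3-dihydro-1-benzofuran-7-yl]-2-(3,5-dimethoxyphenyl)ethan-1-one
Conditions: Dess–Martin periodinane (1.3 equiv), CH2Cl2, 0 °C → rt
Reagents that add atoms: none
Why: Dess–Martin oxidation of a secondary benzylic alcohol under near-neutral conditions; the acid-labile C2'–O1' bond and the electron-rich rings are not expected to react.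

Step 7
Reactants: 16 3-fluoro-5-methoxybenzaldehyde; 17 diethyl (4-methoxybenzyl)phosphonate
Product: 18 1-fluoro-3-methoxy-5-[(E)-2-(4-methoxyphenyl)ethenyl]benzene
Conditions: KOtBu (1.2 equiv), THF, 0 °C → rt
Reagents that add atoms: none
Why: Horner–Wadsworth–Emmons olefination of an aryl aldehyde with a benzylic phosphonate anion, which should give the E-stilbene.

Step 8
Reactants: 18 1-fluoro-3-methoxy-5-[(E)-2-(4-methoxyphenyl)ethenyl]benzene
Product: 20 2-bromo-1-fluoro-3-methoxy-5-[(E)-2-(4-methoxyphenyl)ethenyl]benzene, via C2-lithiated fluorostilbene 19 (not isolated)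
Conditions: LiTMP (1.1 equiv), THF, −78 °C; then BrCCl2CCl2Br, −78 °C → rt
Reagents that add atoms: 1,2-dibromo-1,1,2,2-tetrachloroethane, BrC(Cl)(Cl)C(Cl)(Cl)Br
Why: Directed ortho-metalation at the C–H flanked by fluorine and methoxy, the most acidic position of 18, followed by bromine transfer; at −78 °C aryllithium 19 does not lose LiF and the amide base does not add to the stilbene.

Step 9
Reactants: 15 1-[(2S,3S)-2-(2,4-dimethoxyphenyl)-3-(3,5-dimethoxyphenyl)-4-methoxy-2,3-dihydro-1-benzofuran-7-yl]-2-(3,5-dimethoxyphenyl)ethan-1-one; 20 2-bromo-1-fluoro-3-methoxy-5-[(E)-2-(4-methoxyphenyl)ethenyl]benzene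
Product: 21 1-[(2S,3S)-2-(2,4-dimethoxyphenyl)-3-(3,5-dimethoxyphenyl)-4-methoxy-2,3-dihydro-1-benzofuran-7-yl]-2-(3,5-dimethoxyphenyl)-2-{2-fluoro-6-methoxy-4-[(E)-2-(4-methoxyphenyl)ethenyl]phenyl}ethan-1-one (both epimers at C2 of the ethanone)
Conditions: Pd(OAc)2 (5 mol %), XPhos (10 mol %), NaOtBu (2.2 equiv), toluene, 90 °C
Reagents that add atoms: none
Why: The same palladium-catalysed enolate arylation as in step 2, forming C3–C3a; the ketone α-CH2 is the only site NaOtBu can deprotonate, and the 1,2-disubstituted stilbene is a poor Heck partner beside a ketone enolate.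

Step 10
Reactants: 21 1-[(2S,3S)-2-(2,4-dimethoxyphenyl)-3-(3,5-dimethoxyphenyl)-4-methoxy-2,3-dihydro-1-benzofuran-7-yl]-2-(3,5-dimethoxyphenyl)-2-{2-fluoro-6-methoxy-4-[(E)-2-(4-methoxyphenyl)ethenyl]phenyl}ethan-1-one
Product: 22 (1S,2S)-1-[(2S,3S)-2-(2,4-dimethoxyphenyl)-3-(3,5-dimethoxyphenyl)-4-methoxy-2,3-dihydro-1-benzofuran-7-yl]-2-(3,5-dimethoxyphenyl)-2-{2-fluoro-6-methoxy-4-[(E)-2-(4-methoxyphenyl)ethenyl]phenyl}ethan-1-ol
Conditions: RuCl[(S,S)-TsDPEN](p-cymene) (3 mol %), HCO2H/Et3N (3:2), DMF, 40 °C
Reagents that add atoms: none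
Why: Asymmetric transfer hydrogenation with dynamic kinetic resolution as in step 3; the catalyst sets the carbinol (future C2) as (S), and the interconverting C3 epimers are funnelled to the (S) centre by hydride entry anti to the 2,6-disubstituted ring A aryl (Felkin–Anh). The stilbene is not reduced by the ruthenium hydride, and the outer-ring centres are too remote to override the catalyst.

Step 11
Reactants: 22 (1S,2S)-1-[(2S,3S)-2-(2,4-dimethoxyphenyl)-3-(3,5-dimethoxyphenyl)-4-methoxy-2,3-dihydro-1-benzofuran-7-yl]-2-(3,5-dimethoxyphenyl)-2-{2-fluoro-6-methoxy-4-[(E)-2-(4-methoxyphenyl)ethenyl]phenyl}ethan-1-ol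
Product: 25 (2S,3S)-2-[(2S,3S)-2-(2,4-dimethoxyphenyl)-3-(3,5-dimethoxyphenyl)-4-methoxy-2,3-dihydro-1-benzofuran-7-yl]-3-(3,5-dimethoxyphenyl)-4-methoxy-6-[(E)-2-(4-methoxyphenyl)ethenyl]-2,3-dihydro-1-benzofuran (gnetumontanin B nonamethyl ether), via ring A aryne alkoxide 23 (not isolated), via C7-lithio nonamethyl ether 24 (not isolated)
Conditions: LiTMP (2.5 equiv), THF, −78 → −20 °C; then H2O
Reagents that add atoms: none
Why: The alkoxide–aryne closure of step 4 is used again: metalation next to fluorine, loss of LiF, 5-exo-dig addition of the alkoxide to C7a, and protonation of aryllithium 24 by the liberated amine or on work-up. The aryl–oxygen bond forms with retention at C2 and C3, so the (1S,2S) alcohol gives the trans (2S,3S) inner ring.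

Step 12
Reactants: 25 gnetumontanin B nonamethyl ether
Product: 26 (2S,3S)-2-[(2S,3S)-2-(2,4-dihydroxyphenyl)-3-(3,5-dihydroxyphenyl)-4-hydroxy-2,3-dihydro-1-benzofuran-7-yl]-3-(3,5-dihydroxyphenyl)-6-[(E)-2-(4-hydroxyphenyl)ethenyl]-2,3-dihydro-1-benzofuran-4-ol (gnetumontanin B)
Conditions: BBr3 (20 equiv), CH2Cl2, −78 → 0 °C, dark; then H2O
Reagents that add atoms: none
Why: Lewis-acid cleavage of aryl methyl ethers (boron coordination, bromide attack at methyl), the standard unmasking of permethylated stilbenoid oligomers. Low temperature should limit ionisation of the benzylic ether bonds, and any reversible opening at C2 or C2' can only re-close trans to the fixed C3 or C3' aryl group.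

## Compound list

1 | 3,5-dimethoxyphenylacetic acid | COc1cc(CC(=O)O)cc(OC)c1 | starting material
2 | 1,3-dimethoxybenzene | COc1cccc(OC)c1 | starting material
3 | (3,5-dimethoxyphenyl)acetic trifluoroacetic anhydride | COc1cc(CC(=O)OC(=O)C(F)(F)F)cc(OC)c1 | intermediate
4 | 1-(2,4-dimethoxyphenyl)-2-(3,5-dimethoxyphenyl)ethan-1-one | COc1ccc(C(=O)Cc2cc(OC)cc(OC)c2)c(OC)c1 | intermediate
5 | 2-bromo-1-fluoro-3-methoxybenzene | COc1cccc(F)c1Br | starting material
6 | racemic 1-(2,4-dimethoxyphenyl)-2-(3,5-dimethoxyphenyl)-2-(2-fluoro-6-methoxyphenyl)ethan-1-one | COc1ccc(C(=O)C(c2c(F)cccc2OC)c2cc(OC)cc(OC)c2)c(OC)c1 | intermediate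
7 | (1S,2S)-1-(2,4-dimethoxyphenyl)-2-(3,5-dimethoxyphenyl)-2-(2-fluoro-6-methoxyphenyl)ethan-1-ol | O[C@H](c1ccc(OC)cc1OC)[C@H](c1c(F)cccc1OC)c1cc(OC)cc(OC)c1 | intermediate
8 | N,N-dimethylformamide | CN(C)C=O | starting material
9 | lithium (1S,2S)-1-(2,4-dimethoxyphenyl)-2-(3,5-dimethoxyphenyl)-2-(6-methoxy-2,3-didehydrophenyl)ethan-1-olate (ring B aryne) | [Li]O[C@H](c1ccc(OC)cc1OC)[C@H](C1=C(OC)C=CC#C1)c1cc(OC)cc(OC)c1 | intermediate
10 | [(2S,3S)-2-(2,4-dimethoxyphenyl)-3-(3,5-dimethoxyphenyl)-4-methoxy-2,3-dihydro-1-benzofuran-7-yl]lithium | [Li]c1ccc(OC)c2c1O[C@H](c1ccc(OC)cc1OC)[C@H]2c1cc(OC)cc(OC)c1 | intermediate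
11 | (2S,3S)-2-(2,4-dimethoxyphenyl)-3-(3,5-dimethoxyphenyl)-4-methoxy-2,3-dihydro-1-benzofuran-7-carbaldehyde | O=Cc1ccc(OC)c2c1O[C@H](c1ccc(OC)cc1OC)[C@H]2c1cc(OC)cc(OC)c1 | intermediate
12 | 1-(chloromethyl)-3,5-dimethoxybenzene | COc1cc(CCl)cc(OC)c1 | starting material
13 | 3,5-dimethoxybenzylmagnesium chloride | COc1cc(C[Mg]Cl)cc(OC)c1 | intermediate
14 | 1-[(2S,3S)-2-(2,4-dimethoxyphenyl)-3-(3,5-dimethoxyphenyl)-4-methoxy-2,3-dihydro-1-benzofuran-7-yl]-2-(3,5-dimethoxyphenyl)ethan-1-ol (both carbinol epimers) | OC(Cc1cc(OC)cc(OC)c1)c1ccc(OC)c2c1O[C@H](c1ccc(OC)cc1OC)[C@H]2c1cc(OC)cc(OC)c1 | intermediate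
15 | 1-[(2S,3S)-2-(2,4-dimethoxyphenyl)-3-(3,5-dimethoxyphenyl)-4-methoxy-2,3-dihydro-1-benzofuran-7-yl]-2-(3,5-dimethoxyphenyl)ethan-1-one | O=C(Cc1cc(OC)cc(OC)c1)c1ccc(OC)c2c1O[C@H](c1ccc(OC)cc1OC)[C@H]2c1cc(OC)cc(OC)c1 | intermediate
16 | 3-fluoro-5-methoxybenzaldehyde | COc1cc(F)cc(C=O)c1 | starting material
17 | diethyl (4-methoxybenzyl)phosphonate | CCOP(=O)(Cc1ccc(OC)cc1)OCC | starting material
18 | 1-fluoro-3-methoxy-5-[(E)-2-(4-methoxyphenyl)ethenyl]benzene | COc1ccc(/C=C/c2cc(F)cc(OC)c2)cc1 | intermediate
19 | {2-fluoro-6-methoxy-4-[(E)-2-(4-methoxyphenyl)ethenyl]phenyl}lithium | COc1ccc(/C=C/c2cc(F)c([Li])c(OC)c2)cc1 | intermediate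
20 | 2-bromo-1-fluoro-3-methoxy-5-[(E)-2-(4-methoxyphenyl)ethenyl]benzene | COc1ccc(/C=C/c2cc(F)c(Br)c(OC)c2)cc1 | intermediate
21 | 1-[(2S,3S)-2-(2,4-dimethoxyphenyl)-3-(3,5-dimethoxyphenyl)-4-methoxy-2,3-dihydro-1-benzofuran-7-yl]-2-(3,5-dimethoxyphenyl)-2-{2-fluoro-6-methoxy-4-[(E)-2-(4-methoxyphenyl)ethenyl]phenyl}ethan-1-one (both epimers at C2 of the ethanone) | O=C(c1ccc(OC)c2c1O[C@H](c1ccc(OC)cc1OC)[C@H]2c1cc(OC)cc(OC)c1)C(c1c(F)cc(/C=C/c2ccc(OC)cc2)cc1OC)c1cc(OC)cc(OC)c1 | intermediate
22 | (1S,2S)-1-[(2S,3S)-2-(2,4-dimethoxyphenyl)-3-(3,5-dimethoxyphenyl)-4-methoxy-2,3-dihydro-1-benzofuran-7-yl]-2-(3,5-dimethoxyphenyl)-2-{2-fluoro-6-methoxy-4-[(E)-2-(4-methoxyphenyl)ethenyl]phenyl}ethan-1-ol | O[C@H](c1ccc(OC)c2c1O[C@H](c1ccc(OC)cc1OC)[C@H]2c1cc(OC)cc(OC)c1)[C@H](c1c(F)cc(/C=C/c2ccc(OC)cc2)cc1OC)c1cc(OC)cc(OC)c1 | intermediate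
23 | lithium alkoxide of 22 with ring A as the 2,3-didehydro arene (triple bond between the former C–F carbon and its C–H neighbour) | [Li]O[C@H](c1ccc(OC)c2c1O[C@H](c1ccc(OC)cc1OC)[C@H]2c1cc(OC)cc(OC)c1)[C@H](C1=C(OC)C=C(/C=C/c2ccc(OC)cc2)C#C1)c1cc(OC)cc(OC)c1 | intermediate
24 | 7-lithio derivative of gnetumontanin B nonamethyl ether (lithium on C7 of ring A) | COc1ccc(/C=C/c2cc(OC)c3c(c2[Li])O[C@H](c2ccc(OC)c4c2O[C@H](c2ccc(OC)cc2OC)[C@H]4c2cc(OC)cc(OC)c2)[C@H]3c2cc(OC)cc(OC)c2)cc1 | intermediate
25 | (2S,3S)-2-[(2S,3S)-2-(2,4-dimethoxyphenyl)-3-(3,5-dimethoxyphenyl)-4-methoxy-2,3-dihydro-1-benzofuran-7-yl]-3-(3,5-dimethoxyphenyl)-4-methoxy-6-[(E)-2-(4-methoxyphenyl)ethenyl]-2,3-dihydro-1-benzofuran (gnetumontanin B nonamethyl ether) | COc1ccc(/C=C/c2cc(OC)c3c(c2)O[C@H](c2ccc(OC)c4c2O[C@H](c2ccc(OC)cc2OC)[C@H]4c2cc(OC)cc(OC)c2)[C@H]3c2cc(OC)cc(OC)c2)cc1 | intermediate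
26 | gnetumontanin B, (2S,3S)-2-[(2S,3S)-2-(2,4-dihydroxyphenyl)-3-(3,5-dihydroxyphenyl)-4-hydroxy-2,3-dihydro-1-benzofuran-7-yl]-3-(3,5-dihydroxyphenyl)-6-[(E)-2-(4-hydroxyphenyl)ethenyl]-2,3-dihydro-1-benzofuran-4-ol | Oc1ccc(/C=C/c2cc(O)c3c(c2)O[C@H](c2ccc(O)c4c2O[C@H](c2ccc(O)cc2O)[C@H]4c2cc(O)cc(O)c2)[C@H]3c2cc(O)cc(O)c2)cc1 | target

## Step count and risks

Total step count: 12. Longest linear sequence: 10 steps (steps 1–6 and 9–12); steps 7 and 8 form the ring A branch.

**Step 4 (key step).**
- Risk: proton transfer to the cyclised C7' carbanion from the liberated amine before DMF is added, so that the ring closes without carbon capture. A lesser risk is metalation between methoxy groups followed by formylation there.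
- Fallback (from 7, back to 11): the order of events is reversed and the aryne avoided. Alcohol 7 is metalated with LiTMP at −78 °C and DMF is added at that temperature, where the fluorine-stabilised aryllithium neither loses LiF nor is basic enough to be quenched by the amine. This should give 3-[(1S,2S)-2-(2,4-dimethoxyphenyl)-1-(3,5-dimethoxyphenyl)-2-hydroxyethyl]-2-fluoro-4-methoxybenzaldehyde F1. Its fluoride is now ortho to a formyl group, and K2CO3 in DMF at 60 °C should close the ring by intramolecular nucleophilic aromatic substitution to 11.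

**Step 3.**
- Risk: enolisation of the crowded α-carbon lagging behind hydride transfer, weak discrimination between the two α-aryl groups, or sluggish reduction of a hindered, electron-rich ketone. Any of these erodes diastereo- and enantiocontrol or conversion.
- Fallback (from 6, back to 7): substrate-controlled Felkin–Anh reduction of racemic 6 with LiBH(s-Bu)3 in THF at −78 °C should give 7 together with its mirror image, (1R,2R)-1-(2,4-dimethoxyphenyl)-2-(3,5-dimethoxyphenyl)-2-(2-fluoro-6-methoxyphenyl)ethan-1-ol F2. The racemate is resolved by preparative chromatography on a chiral stationary phase and 7 is carried on.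

**Step 10.**
- Risk: the same as in step 3, plus a possible mismatch between the catalyst's preference and the resident outer-ring centres, which would show as slow reduction or poor selection between the C3 epimers.
- Fallback (from 21, back to 22): LiBH(s-Bu)3 reduces both C3 epimers of 21 under Felkin–Anh control to 22 and to (1R,2R)-1-[(2S,3S)-2-(2,4-dimethoxyphenyl)-3-(3,5-dimethoxyphenyl)-4-methoxy-2,3-dihydro-1-benzofuran-7-yl]-2-(3,5-dimethoxyphenyl)-2-{2-fluoro-6-methoxy-4-[(E)-2-(4-methoxyphenyl)ethenyl]phenyl}ethan-1-ol F3. These are diastereomers and separable on silica. F3 is returned to 21 by Dess–Martin oxidation and brief base equilibration, and recycled.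

**Step 11.**
- Risk: deprotonation at the doubly benzylic C3'–H of the existing outer ring with expulsion of the O1' phenoxide (ring opening), or attack of the base on the stilbene, competing with metalation next to fluorine.
- Fallback (from 15, back to 26): no strong base is used after step 4, and the inner ring is closed at C2–O1 instead. Commercial 4-bromo-3,5-dimethoxybenzaldehyde and 17 give by olefination 2-bromo-1,3-dimethoxy-5-[(E)-2-(4-methoxyphenyl)ethenyl]benzene F4. Enolate arylation of 15 with F4 (conditions of step 9) gives 1-[(2S,3S)-2-(2,4-dimethoxyphenyl)-3-(3,5-dimethoxyphenyl)-4-methoxy-2,3-dihydro-1-benzofuran-7-yl]-2-(3,5-dimethoxyphenyl)-2-{2,6-dimethoxy-4-[(E)-2-(4-methoxyphenyl)ethenyl]phenyl}ethan-1-one F5. Transfer hydrogenation as in step 10 gives the (1S,2S) alcohol (1S,2S)-1-[(2S,3S)-2-(2,4-dimethoxyphenyl)-3-(3,5-dimethoxyphenyl)-4-methoxy-2,3-dihydro-1-benzofuran-7-yl]-2-(3,5-dimethoxyphenyl)-2-{2,6-dimethoxy-4-[(E)-2-(4-methoxyphenyl)ethenyl]phenyl}ethan-1-ol F6. BBr3 then removes all ten methyl groups and ionises the C2 carbinol. The cation is captured by either of the two equivalent ortho hydroxyls of ring A, trans to the C3 aryl group fixed in the reduction, which leads directly to 26.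

**Step 12.**
- Risk: ionisation of the C2–O1 and C2'–O1' bonds under the Lewis acid, followed by capture of the cations by neighbouring resorcinol rings instead of re-closure, and E/Z isomerisation of the stilbene.
- Fallback (from 25, back to 26): electrophilic ether cleavage is replaced by nucleophilic demethylation with NaSEt in DMF at 120–140 °C. Thiolate attacks the methyl carbons and no benzylic cation can form. No new compound is isolated on the way.

## Further compounds

F1 | step 4 | 3-[(1S,2S)-2-(2,4-dimethoxyphenyl)-1-(3,5-dimethoxyphenyl)-2-hydroxyethyl]-2-fluoro-4-methoxybenzaldehyde | O[C@H](c1ccc(OC)cc1OC)[C@H](c1c(F)c(C=O)ccc1OC)c1cc(OC)cc(OC)c1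
F2 | step 3 | (1R,2R)-1-(2,4-dimethoxyphenyl)-2-(3,5-dimethoxyphenyl)-2-(2-fluoro-6-methoxyphenyl)ethan-1-ol | O[C@@H](c1ccc(OC)cc1OC)[C@@H](c1c(F)cccc1OC)c1cc(OC)cc(OC)c1
F3 | step 10 | (1R,2R)-1-[(2S,3S)-2-(2,4-dimethoxyphenyl)-3-(3,5-dimethoxyphenyl)-4-methoxy-2,3-dihydro-1-benzofuran-7-yl]-2-(3,5-dimethoxyphenyl)-2-{2-fluoro-6-methoxy-4-[(E)-2-(4-methoxyphenyl)ethenyl]phenyl}ethan-1-ol | O[C@@H](c1ccc(OC)c2c1O[C@H](c1ccc(OC)cc1OC)[C@H]2c1cc(OC)cc(OC)c1)[C@@H](c1c(F)cc(/C=C/c2ccc(OC)cc2)cc1OC)c1cc(OC)cc(OC)c1
F4 | step 11 | 2-bromo-1,3-dimethoxy-5-[(E)-2-(4-methoxyphenyl)ethenyl]benzene | COc1ccc(/C=C/c2cc(OC)c(Br)c(OC)c2)cc1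
F5 | step 11 | 1-[(2S,3S)-2-(2,4-dimethoxyphenyl)-3-(3,5-dimethoxyphenyl)-4-methoxy-2,3-dihydro-1-benzofuran-7-yl]-2-(3,5-dimethoxyphenyl)-2-{2,6-dimethoxy-4-[(E)-2-(4-methoxyphenyl)ethenyl]phenyl}ethan-1-one (both epimers at C2 of the ethanone) | O=C(c1ccc(OC)c2c1O[C@H](c1ccc(OC)cc1OC)[C@H]2c1cc(OC)cc(OC)c1)C(c1c(OC)cc(/C=C/c2ccc(OC)cc2)cc1OC)c1cc(OC)cc(OC)c1
F6 | step 11 | (1S,2S)-1-[(2S,3S)-2-(2,4-dimethoxyphenyl)-3-(3,5-dimethoxyphenyl)-4-methoxy-2,3-dihydro-1-benzofuran-7-yl]-2-(3,5-dimethoxyphenyl)-2-{2,6-dimethoxy-4-[(E)-2-(4-methoxyphenyl)ethenyl]phenyl}ethan-1-ol | O[C@H](c1ccc(OC)c2c1O[C@H](c1ccc(OC)cc1OC)[C@H]2c1cc(OC)cc(OC)c1)[C@H](c1c(OC)cc(/C=C/c2ccc(OC)cc2)cc1OC)c1cc(OC)cc(OC)c1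
F0 | step 12 | none | none
A1 | alternative 1 | pentamethyl ether dimethyl ester of the bis(trans-2-aryl-2,3-dihydrobenzofuran-3-carboxylic acid) core, CO2Me at C3 and C3' | COc1ccc(/C=C/c2cc(OC)c3c(c2)O[C@H](c2ccc(OC)c4c2O[C@H](c2ccc(OC)cc2OC)[C@H]4C(=O)OC)[C@H]3C(=O)OC)cc1
A2 | alternative 2 | ring A resorcinol mono-triisopropylsilyl ether carrying the C3 aryl group, the C2 tert-butyldimethylsilyl ether and the outer dihydrobenzofuran | COc1ccc(/C=C/c2cc(O)c([C@H](c3cc(OC)cc(OC)c3)[C@@H](O[Si](C)(C)C(C)(C)C)c3ccc(OC)c4c3O[C@H](c3ccc(OC)cc3OC)[C@H]4c3cc(OC)cc(OC)c3)c(O[Si](C(C)C)(C(C)C)C(C)C)c2)cc1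
A3 | alternative 3 | (2S,3S)-7-[(tert-butyldimethylsilyloxy)methyl]-2-(2,4-dimethoxyphenyl)-3-(3,5-dimethoxyphenyl)-4-methoxy-2,3-dihydro-1-benzofuran | CC(C)(C)[Si](C)(C)OCc1ccc(OC)c2c1O[C@H](c1ccc(OC)cc1OC)[C@H]2c1cc(OC)cc(OC)c1
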